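## Retrosynthetic overview

1. Target ⇒ global desilylation, Yamaguchi ester at O–C7′ and side-chain acetate ⇒ two azaphilone units joined at C5′=C9′ by a biomimetic vinylogous Knoevenagel condensation of the 1H-isochromene-6,8-dione 32 (nucleophilic C5′H2) with the mitorubrinal-type enal 20.
2. In each unit the cyclohexenedione ring is closed last, on a preformed dihydropyran, by a formal anionic [4+2] annulation: a lactic-acid dioxolanone enolate (C7–C8) plus a (2,3-dihydro-4H-pyran-4-ylidene)acetyl chloride (C6–C5–C4a–C8a) gives the C6–C7 and C8–C8a bonds. (R)-Lactic acid serves the orsellinate half (7S), (S)-lactic acid the fatty-acyl half (7′R).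
3. Enabling feature: in the carbocycle, C6(=O)–C7(Me)(O-acyl)–C8(=O) is a C-acylated lactic acid (C7 = α-carbon, C8 = carboxyl carbon). C8a is tied to the acyl carbon C6 through C4a=C5, so it is the γ-carbon of the C6 enone and, as the ring CH2 next to C1, the only γ-position that can be deprotonated.
4. The pyran rings come first, by cyclodehydration of δ-hydroxy-β-diketones (ketone 5 + Weinreb amides 3 or 23). The right half is then dehydrogenated at C1 to the azaphilone, acylated with silylated orsellinoyl chloride and unmasked to the enal.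
5. The (16R)-16-hydroxylinoleic acid 43 comes from (R)-1,2-epoxybutane by two Z-selective Wittig reactions.

Key step: step 8

Assumption: isochromene numbering (C1, O2, C3, C4, C4a, C5–C8, C8a) is used, primed for the fatty-acyl half, with linker carbons C9′–C11′. The vinylogous acids 14, 31 and 32 are drawn as their 5H-diketo tautomers, and the ylidene compounds 8, 9, 12, 13, 26, 27, 29 and 30 are E/Z mixtures at the exocyclic C=C, which is inconsequential.

## Route

Step 1
Reactants: 1 diethyl [2-(methoxy(methyl)amino)-2-oxoethyl]phosphonate; 2 2,2-dimethoxyacetaldehyde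
Product: 3 (2E)-N,4,4-trimethoxy-N-methylbut-2-enamide
Conditions: LiCl, DBU, MeCN, 0 → 23 °C (2 as dried extract of the aqueous solution)
Reagents that add atoms: none
Why: Horner–Wadsworth–Emmons olefination under Masamune–Roush conditions, in which the amide-stabilised phosphonate anion should give the E-alkene.

Step 2
Reactants: 4 4-hydroxybutan-2-one
Product: 5 4-(triethylsilyloxy)butan-2-one
Conditions: TESCl, imidazole, CH2Cl2, 0 °C
Reagents that add atoms: chlorotriethylsilane CC[Si](Cl)(CC)CC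
Why: Standard silylation of a primary alcohol; the labile TES group is chosen so that it can later be removed in the presence of TBS ethers and an acetal.

Step 3
Reactants: 5 4-(triethylsilyloxy)butan-2-one; 3 (2E)-N,4,4-trimethoxy-N-methylbut-2-enamide
Product: 6 (6E)-8,8-dimethoxy-1-(triethylsilyloxy)oct-6-ene-3,5-dione
Conditions: LDA, THF, −78 °C; then 3, −78 → −20 °C; aq. NH4Cl
Reagents that add atoms: none
Why: Crossed Claisen acylation of the kinetic methyl-side lithium enolate by a Weinreb amide, whose chelated tetrahedral adduct prevents over-addition, while 1,4-addition to the amide-deactivated alkene should be slow.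

Step 4
Reactants: 6 (6E)-8,8-dimethoxy-1-(triethylsilyloxy)oct-6-ene-3,5-dione
Product: 7 6-[(1E)-3,3-dimethoxyprop-1-en-1-yl]-2,3-dihydro-4H-pyran-4-one
Conditions: CSA (10 mol %), MeOH, 0 → 40 °C; Et3N
Reagents that add atoms: none
Why: Acid methanolysis of the TES ether followed by cyclodehydration of the δ-hydroxy-β-diketone (hemiketalisation at the distal ketone, loss of water) gives the vinylogous ester, while the dimethyl acetal only exchanges with the solvent.

Step 5
Reactants: 7 6-[(1E)-3,3-dimethoxyprop-1-en-1-yl]-2,3-dihydro-4H-pyran-4-one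
Product: 8 methyl 2-{6-[(1E)-3,3-dimethoxyprop-1-en-1-yl]-2,3-dihydro-4H-pyran-4-ylidene}acetate
Conditions: methyl (trimethylsilyl)acetate, LDA, THF, −78 °C; then 7, −78 → 0 °C
Reagents that add atoms: methyl (trimethylsilyl)acetate COC(=O)C[Si](C)(C)C
Why: Peterson olefination, in which the α-silyl ester enolate adds 1,2 to the poorly electrophilic vinylogous-ester carbonyl and eliminates Me3SiOLi to give the push–pull dienoate.

Step 6
Reactants: 8 methyl 2-{6-[(1E)-3,3-dimethoxyprop-1-en-1-yl]-2,3-dihydro-4H-pyran-4-ylidene}acetate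
Product: 9 potassium 2-{6-[(1E)-3,3-dimethoxyprop-1-en-1-yl]-2,3-dihydro-4H-pyran-4-ylidene}acetate
Conditions: KOSiMe3, THF, 23 °C
Reagents that add atoms: potassium trimethylsilanolate C[Si](C)(C)[O-].[K+]
Why: Anhydrous ester cleavage by trimethylsilanolate gives the carboxylate salt directly, so the free acid of an acid-sensitive dienol ether is never handled.

Step 7
Reactants: 10 (R)-lactic acid
Product: 11 (2R,5R)-2-tert-butyl-5-methyl-1,3-dioxolan-4-one
Conditions: pivalaldehyde, TsOH·H2O (cat.), pentane, reflux (Dean–Stark); crystallisation at −78 °C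
Reagents that add atoms: pivalaldehyde CC(C)(C)C=O
Why: Acid-catalysed acetalisation with water removal gives mainly the cis acetal, purified by crystallisation; the lactate centre is untouched and the new acetal centre is set cis to methyl by thermodynamic control.

Step 8
Reactants: 9 potassium 2-{6-[(1E)-3,3-dimethoxyprop-1-en-1-yl]-2,3-dihydro-4H-pyran-4-ylidene}acetate; 11 (2R,5R)-2-tert-butyl-5-methyl-1,3-dioxolan-4-one
Product: 14 (7S)-7-hydroxy-3-[(1E)-3,3-dimethoxyprop-1-en-1-yl]-7-methyl-1H-isochromene-6,8(5H,7H)-dione, via acid chloride 12 (not isolated), via C-acylated dioxolanone 13 (not isolated)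
Conditions: 9, (COCl)2, CH2Cl2, 0 °C, evaporate; Li enolate of 11 (LDA, THF, −78 °C), then 12; LiHMDS, −78 → −20 °C; AcOH
Reagents that add atoms: none
Why: Proposed new method: the lithium enolate of 11 is C-acylated by acid chloride 12 on the face anti to the tert-butyl group (C6–C7 bond), then LiHMDS removes a ring-CH2 proton γ to the new ketone and the dienolate carbon C8a attacks the dioxolanone carbonyl C8, whose acetal oxygen leaves with loss of pivalaldehyde (C8–C8a bond). The closest known reactions are the Hauser–Kraus and Staunton–Weinreb anionic [4+2] annulations (four-carbon unit with a nucleophilic and an acyl terminus) and the Claisen-type opening of 1,3-dioxolan-4-ones by ester enolates with release of the carbonyl component. The carbocycle closes by a 6-(enolendo)-exo-trig acyl substitution. C7 is set as S by the tert-butyl acetal centre of 11 (self-regeneration of the lactate stereocentre, acyl group entering where hydrogen was) and, being quaternary, cannot epimerise later. The step needs closure through C8a and not through C5 or C4: C5 closure would give a four-membered ring, C4 carries only a vinylic hydrogen, and the dienolate rotamer with C7 syn to C4a should be reached by reversible C5 protonation by HN(SiMe3)2. Deprotonation of the doubly activated C8a–H of the product should make the sequence irreversible and keep the tertiary alkoxide from an α-ketol shift until the acetic acid quench.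

Step 9
Reactants: 14 (7S)-7-hydroxy-3-[(1E)-3,3-dimethoxyprop-1-en-1-yl]-7-methyl-1H-isochromene-6,8(5H,7H)-dione
Product: 15 (7S)-7-hydroxy-3-[(1E)-3,3-dimethoxyprop-1-en-1-yl]-7-methyl-6H-isochromene-6,8(7H)-dione
Conditions: DDQ, NaHCO3, CH2Cl2, 0 → 23 °C
Reagents that add atoms: none
Why: DDQ dehydrogenation, in which hydride is abstracted from the C1 methylene (α to the ring oxygen and allylic to C8a=C4a) to give an O-protonated azaphilone (benzopyrylium level) that loses a proton; C7 is not involved.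

Step 10
Reactants: 16 orsellinic acid
Product: 17 tert-butyldimethylsilyl 2,4-bis(tert-butyldimethylsilyloxy)-6-methylbenzoate
Conditions: TBSCl, imidazole, DMF, 23 → 50 °C
Reagents that add atoms: tert-butylchlorodimethylsilane CC(C)(C)[Si](C)(C)Cl
Why: Exhaustive silylation protects both phenols and turns the acid into a silyl ester that is a neutral precursor of the acid chloride.

Step 11
Reactants: 15 (7S)-7-hydroxy-3-[(1E)-3,3-dimethoxyprop-1-en-1-yl]-7-methyl-6H-isochromene-6,8(7H)-dione; 17 tert-butyldimethylsilyl 2,4-bis(tert-butyldimethylsilyloxy)-6-methylbenzoate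
Product: 19 (7S)-3-[(1E)-3,3-dimethoxyprop-1-en-1-yl]-7-methyl-6,8-dioxo-7,8-dihydro-6H-isochromen-7-yl 2,4-bis(tert-butyldimethylsilyloxy)-6-methylbenzoate, via aroyl chloride 18 (not isolated)
Conditions: 17, (COCl)2, DMF (cat.), CH2Cl2, 0 → 23 °C, evaporate; 15, Et3N, DMAP, CH2Cl2, 23 → 40 °C
Reagents that add atoms: none
Why: The silyl ester is converted into the acid chloride under neutral conditions and DMAP-mediated acylation of the tertiary C7 alcohol follows (the azaphilone has no other hydroxyl or enol after step 9); the C7–O bond is not broken, so the configuration is retained.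

Step 12
Reactants: 19 (7S)-3-[(1E)-3,3-dimethoxyprop-1-en-1-yl]-7-methyl-6,8-dioxo-7,8-dihydro-6H-isochromen-7-yl 2,4-bis(tert-butyldimethylsilyloxy)-6-methylbenzoate
Product: 20 (7S)-7-methyl-6,8-dioxo-3-[(1E)-3-oxoprop-1-en-1-yl]-7,8-dihydro-6H-isochromen-7-yl 2,4-bis(tert-butyldimethylsilyloxy)-6-methylbenzoate
Conditions: PPTS, acetone/H2O, 23 °C
Reagents that add atoms: water O
Why: Mild acid hydrolysis of the allylic dimethyl acetal, which ionises easily with help from the pyran oxygen, should leave aryl silyl ethers and the ester intact.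

Step 13
Reactants: 21 ethyl (S)-3-hydroxybutanoate
Product: 22 (S)-3-hydroxy-N-methoxy-N-methylbutanamide
Conditions: MeNH(OMe)·HCl, i-PrMgCl, THF, −20 → 0 °C
Reagents that add atoms: N,O-dimethylhydroxylamine hydrochloride CNOC.Cl
Why: Weinreb amide formation by aminolysis of the ester with the magnesium amide; the stereocentre is not involved.

Step 14
Reactants: 22 (S)-3-hydroxy-N-methoxy-N-methylbutanamide
Product: 23 (S)-3-(tert-butyldimethylsilyloxy)-N-methoxy-N-methylbutanamide
Conditions: TBSCl, imidazole, DMF, 23 °C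
Reagents that add atoms: tert-butylchlorodimethylsilane CC(C)(C)[Si](C)(C)Cl
Why: Standard silylation of the secondary alcohol, so that it survives the enolate steps.

Step 15
Reactants: 5 4-(triethylsilyloxy)butan-2-one; 23 (S)-3-(tert-butyldimethylsilyloxy)-N-methoxy-N-methylbutanamide
Product: 24 (7S)-7-(tert-butyldimethylsilyloxy)-1-(triethylsilyloxy)octane-3,5-dione
Conditions: LDA, THF, −78 °C; then 23, −78 → −20 °C; aq. NH4Cl
Reagents that add atoms: none
Why: Crossed Claisen acylation of the kinetic methyl-side enolate by a Weinreb amide, as in step 3; the chelated adduct also prevents β-elimination of the silyloxy group.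

Step 16
Reactants: 24 (7S)-7-(tert-butyldimethylsilyloxy)-1-(triethylsilyloxy)octane-3,5-dione
Product: 25 6-[(2S)-2-(tert-butyldimethylsilyloxy)propyl]-2,3-dihydro-4H-pyran-4-one
Conditions: PPTS, MeOH, 23 → 40 °C
Reagents that add atoms: none
Why: Selective methanolysis of the primary TES ether and cyclodehydration of the δ-hydroxy-β-diketone, as in step 4; the secondary TBS ether should survive PPTS.

Step 17
Reactants: 25 6-[(2S)-2-(tert-butyldimethylsilyloxy)propyl]-2,3-dihydro-4H-pyran-4-one
Product: 26 methyl 2-{6-[(2S)-2-(tert-butyldimethylsilyloxy)propyl]-2,3-dihydro-4H-pyran-4-ylidene}acetate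
Conditions: methyl (trimethylsilyl)acetate, LDA, THF, −78 °C; then 25, −78 → 0 °C
Reagents that add atoms: methyl (trimethylsilyl)acetate COC(=O)C[Si](C)(C)C
Why: Peterson olefination of the vinylogous-ester carbonyl, as in step 5.

Step 18
Reactants: 26 methyl 2-{6-[(2S)-2-(tert-butyldimethylsilyloxy)propyl]-2,3-dihydro-4H-pyran-4-ylidene}acetate
Product: 27 potassium 2-{6-[(2S)-2-(tert-butyldimethylsilyloxy)propyl]-2,3-dihydro-4H-pyran-4-ylidene}acetate
Conditions: KOSiMe3, THF, 23 °C
Reagents that add atoms: potassium trimethylsilanolate C[Si](C)(C)[O-].[K+]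
Why: Anhydrous ester cleavage to the carboxylate salt, as in step 6; the alkyl silyl ether is inert to silanolate at room temperature.

Step 19
Reactants: 27 potassium 2-{6-[(2S)-2-(tert-butyldimethylsilyloxy)propyl]-2,3-dihydro-4H-pyran-4-ylidene}acetate; 28 (2S,5S)-2-tert-butyl-5-methyl-1,3-dioxolan-4-one
Product: 31 (7R)-3-[(2S)-2-(tert-butyldimethylsilyloxy)propyl]-7-hydroxy-7-methyl-1H-isochromene-6,8(5H,7H)-dione, via acid chloride 29 (not isolated), via C-acylated dioxolanone 30 (not isolated)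
Conditions: 27, (COCl)2, CH2Cl2, 0 °C, evaporate; Li enolate of 28 (LDA, THF, −78 °C), then 29; LiHMDS, −78 → −20 °C; AcOH
Reagents that add atoms: none
Why: Proposed new method: the same lactate-enolate C-acylation and vinylogous Dieckmann annulation as in step 8 (anti-to-tert-butyl C-acylation forms C6′–C7′, γ-deprotonation of the ring CH2 and 6-(enolendo)-exo-trig attack of C8a′ on the dioxolanone carbonyl forms C8′–C8a′ with loss of pivalaldehyde; closest known types are the Hauser–Kraus and Staunton–Weinreb annulations and the Claisen-type opening of 1,3-dioxolan-4-ones), here with the (2S,5S)-auxiliary so that its tert-butyl acetal centre sets C7′ as R.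

Step 20
Reactants: 31 (7R)-3-[(2S)-2-(tert-butyldimethylsilyloxy)propyl]-7-hydroxy-7-methyl-1H-isochromene-6,8(5H,7H)-dione
Product: 32 (7R)-7-hydroxy-3-[(2S)-2-hydroxypropyl]-7-methyl-1H-isochromene-6,8(5H,7H)-dione
Conditions: HF·pyridine, pyridine, THF, 0 → 23 °C
Reagents that add atoms: none
Why: Buffered fluoride cleavage of the secondary silyl ether avoids strong base that could trigger an α-ketol shift; no stereocentre is touched.

Step 21
Reactants: 32 (7R)-7-hydroxy-3-[(2S)-2-hydroxypropyl]-7-methyl-1H-isochromene-6,8(5H,7H)-dione; 20 (7S)-7-methyl-6,8-dioxo-3-[(1E)-3-oxoprop-1-en-1-yl]-7,8-dihydro-6H-isochromen-7-yl 2,4-bis(tert-butyldimethylsilyloxy)-6-methylbenzoate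
Product: 33 (7S)-3-{(1E,3E)-3-[(7R)-7-hydroxy-3-((2S)-2-hydroxypropyl)-7-methyl-6,8-dioxo-7,8-dihydro-1H-isochromen-5(6H)-ylidene]prop-1-en-1-yl}-7-methyl-6,8-dioxo-7,8-dihydro-6H-isochromen-7-yl 2,4-bis(tert-butyldimethylsilyloxy)-6-methylbenzoate
Conditions: pyridine, AcOH (cat.), 4 Å MS, CH2Cl2, 23 °C
Reagents that add atoms: none
Why: Biomimetic Knoevenagel condensation of the vinylogous acid (C5′H2, activated by both carbonyls) with the enal; the new C5′=C9′ bond should settle as E (chain anti to C6′=O, as in the natural product) under thermodynamic control, and no primary amine is used because azaphilones are converted by them into vinylogous pyridones.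

Step 22
Reactants: 33 (the dienylidene-linked diol named in step 21)
Product: 34 (7S)-3-{(1E,3E)-3-[(7R)-3-((2S)-2-acetoxypropyl)-7-hydroxy-7-methyl-6,8-dioxo-7,8-dihydro-1H-isochromen-5(6H)-ylidene]prop-1-en-1-yl}-7-methyl-6,8-dioxo-7,8-dihydro-6H-isochromen-7-yl 2,4-bis(tert-butyldimethylsilyloxy)-6-methylbenzoate
Conditions: Ac2O, pyridine, CH2Cl2, 0 °C
Reagents that add atoms: acetic anhydride CC(=O)OC(C)=O
Why: Selective acetylation of the secondary alcohol, since the hindered tertiary α-ketol is not acylated without DMAP and no enol is left after step 21.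

Step 23
Reactants: 35 (R)-2-ethyloxirane
Product: 36 (R)-hept-6-en-3-ol
Conditions: allylMgCl, CuI (10 mol %), THF, −30 → 0 °C
Reagents that add atoms: allylmagnesium chloride C=CC[Mg]Cl
Why: Copper-catalysed epoxide opening at the unsubstituted carbon leaves the stereocentre untouched, so the R descriptor carries over.

Step 24
Reactants: 36 (R)-hept-6-en-3-ol
Product: 37 (R)-tert-butyl(hept-6-en-3-yloxy)dimethylsilane
Conditions: TBSCl, imidazole, DMF, 23 °C
Reagents that add atoms: tert-butylchlorodimethylsilane CC(C)(C)[Si](C)(C)Cl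
Why: Standard silylation; the TBS ether is kept to the final step.

Step 25
Reactants: 37 (R)-tert-butyl(hept-6-en-3-yloxy)dimethylsilane
Product: 38 (R)-4-(tert-butyldimethylsilyloxy)hexanal
Conditions: O3, CH2Cl2, −78 °C; then PPh3
Reagents that add atoms: ozone [O-][O+]=O
Why: Ozonolysis of the terminal alkene with reductive work-up gives the aldehyde without affecting the silyl ether.

Step 26
Reactants: 38 (R)-4-(tert-butyldimethylsilyloxy)hexanal; 39 (3,3-diisopropoxypropyl)triphenylphosphonium bromide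
Product: 40 tert-butyl{[(3R,6Z)-9,9-diisopropoxynon-6-en-3-yl]oxy}dimethylsilane
Conditions: 39, NaHMDS, THF, −78 °C; then 38, −78 → 23 °C
Reagents that add atoms: none
Why: Wittig reaction of a non-stabilised ylide under lithium-free conditions should give the Z-alkene (C12=C13) by kinetic control.

Step 27
Reactants: 40 tert-butyl{[(3R,6Z)-9,9-diisopropoxynon-6-en-3-yl]oxy}dimethylsilane
Product: 41 (3Z,7R)-7-(tert-butyldimethylsilyloxy)non-3-enal
Conditions: TsOH·H2O (cat.), acetone/H2O, 23 °C; used at once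
Reagents that add atoms: water O
Why: Mild acetal hydrolysis frees the β,γ-unsaturated aldehyde, which is used immediately to avoid migration of the Z-alkene into conjugation.

Step 28
Reactants: 41 (3Z,7R)-7-(tert-butyldimethylsilyloxy)non-3-enal; 42 (8-carboxyoctyl)triphenylphosphonium bromide
Product: 43 (9Z,12Z,16R)-16-(tert-butyldimethylsilyloxy)octadeca-9,12-dienoic acid
Conditions: 42, NaHMDS (2.1 equiv), THF, 0 °C; then 41, −78 → 23 °C; aq. NaH2PO4
Reagents that add atoms: none
Why: Second Z-selective Wittig reaction of the carboxylate ylide sets the C9=C10 alkene and delivers the skipped Z,Z-diene acid directly.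

Step 29
Reactants: 34 (the monoacetate named in step 22); 43 (9Z,12Z,16R)-16-(tert-butyldimethylsilyloxy)octadeca-9,12-dienoic acid
Product: 45 tris(tert-butyldimethylsilyl) ether of the target, via mixed anhydride 44 (not isolated)
Conditions: 43, 2,4,6-trichlorobenzoyl chloride, Et3N, THF, 23 °C; then 34, DMAP, toluene, 23 → 40 °C
Reagents that add atoms: none
Why: Yamaguchi esterification, in which DMAP transfers the unhindered fatty acyl group of the mixed anhydride to the tertiary C7′ alcohol, the only free hydroxyl of 34, with retention at C7′.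

Step 30
Reactants: 45 tris(tert-butyldimethylsilyl) ether of the target
Product: 46 target
Conditions: HF·pyridine, pyridine, THF, 0 → 23 °C
Reagents that add atoms: none
Why: Buffered fluoride cleaves the two aryl and one secondary alkyl silyl ethers in one operation and should leave the esters, enol ethers and polyene untouched.

## Compound list

1 | diethyl [2-(methoxy(methyl)amino)-2-oxoethyl]phosphonate | CCOP(=O)(CC(=O)N(C)OC)OCC | starting material
2 | 2,2-dimethoxyacetaldehyde | COC(OC)C=O | starting material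
3 | (2E)-N,4,4-trimethoxy-N-methylbut-2-enamide | CON(C)C(=O)/C=C/C(OC)OC | intermediate
4 | 4-hydroxybutan-2-one | CC(=O)CCO | starting material
5 | 4-(triethylsilyloxy)butan-2-one | CC(=O)CCO[Si](CC)(CC)CC | intermediate
6 | (6E)-8,8-dimethoxy-1-(triethylsilyloxy)oct-6-ene-3,5-dione | COC(OC)/C=C/C(=O)CC(=O)CCO[Si](CC)(CC)CC | intermediate
7 | 6-[(1E)-3,3-dimethoxyprop-1-en-1-yl]-2,3-dihydro-4H-pyran-4-one | COC(OC)/C=C/C1=CC(=O)CCO1 | intermediate
8 | methyl 2-{6-[(1E)-3,3-dimethoxyprop-1-en-1-yl]-2,3-dihydro-4H-pyran-4-ylidene}acetate | COC(=O)C=C1CCOC(/C=C/C(OC)OC)=C1 | intermediate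
9 | potassium 2-{6-[(1E)-3,3-dimethoxyprop-1-en-1-yl]-2,3-dihydro-4H-pyran-4-ylidene}acetate | [K+].[O-]C(=O)C=C1CCOC(/C=C/C(OC)OC)=C1 | intermediate
10 | (R)-lactic acid | C[C@@H](O)C(=O)O | starting material
11 | (2R,5R)-2-tert-butyl-5-methyl-1,3-dioxolan-4-one | C[C@H]1O[C@@H](C(C)(C)C)OC1=O | intermediate
12 | 2-{6-[(1E)-3,3-dimethoxyprop-1-en-1-yl]-2,3-dihydro-4H-pyran-4-ylidene}acetyl chloride | ClC(=O)C=C1CCOC(/C=C/C(OC)OC)=C1 | intermediate
13 | (2R,5S)-2-tert-butyl-5-methyl-5-(2-{6-[(1E)-3,3-dimethoxyprop-1-en-1-yl]-2,3-dihydro-4H-pyran-4-ylidene}acetyl)-1,3-dioxolan-4-one | C[C@@]1(C(=O)C=C2CCOC(/C=C/C(OC)OC)=C2)O[C@@H](C(C)(C)C)OC1=O | intermediate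
14 | (7S)-7-hydroxy-3-[(1E)-3,3-dimethoxyprop-1-en-1-yl]-7-methyl-1H-isochromene-6,8(5H,7H)-dione | COC(OC)/C=C/C1=CC2=C(CO1)C(=O)[C@@](C)(O)C(=O)C2 | intermediate
15 | (7S)-7-hydroxy-3-[(1E)-3,3-dimethoxyprop-1-en-1-yl]-7-methyl-6H-isochromene-6,8(7H)-dione | COC(OC)/C=C/C1=CC2=CC(=O)[C@](C)(O)C(=O)C2=CO1 | intermediate
16 | orsellinic acid (2,4-dihydroxy-6-methylbenzoic acid) | Cc1cc(O)cc(O)c1C(=O)O | starting material
17 | tert-butyldimethylsilyl 2,4-bis(tert-butyldimethylsilyloxy)-6-methylbenzoate | Cc1cc(O[Si](C)(C)C(C)(C)C)cc(O[Si](C)(C)C(C)(C)C)c1C(=O)O[Si](C)(C)C(C)(C)C | intermediate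
18 | 2,4-bis(tert-butyldimethylsilyloxy)-6-methylbenzoyl chloride | Cc1cc(O[Si](C)(C)C(C)(C)C)cc(O[Si](C)(C)C(C)(C)C)c1C(Cl)=O | intermediate
19 | (7S)-3-[(1E)-3,3-dimethoxyprop-1-en-1-yl]-7-methyl-6,8-dioxo-7,8-dihydro-6H-isochromen-7-yl 2,4-bis(tert-butyldimethylsilyloxy)-6-methylbenzoate | COC(OC)/C=C/C1=CC2=CC(=O)[C@](C)(OC(=O)c3c(C)cc(O[Si](C)(C)C(C)(C)C)cc3O[Si](C)(C)C(C)(C)C)C(=O)C2=CO1 | intermediate
20 | (7S)-7-methyl-6,8-dioxo-3-[(1E)-3-oxoprop-1-en-1-yl]-7,8-dihydro-6H-isochromen-7-yl 2,4-bis(tert-butyldimethylsilyloxy)-6-methylbenzoate | O=C/C=C/C1=CC2=CC(=O)[C@](C)(OC(=O)c3c(C)cc(O[Si](C)(C)C(C)(C)C)cc3O[Si](C)(C)C(C)(C)C)C(=O)C2=CO1 | intermediate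
21 | ethyl (S)-3-hydroxybutanoate | C[C@H](O)CC(=O)OCC | starting material
22 | (S)-3-hydroxy-N-methoxy-N-methylbutanamide | C[C@H](O)CC(=O)N(C)OC | intermediate
23 | (S)-3-(tert-butyldimethylsilyloxy)-N-methoxy-N-methylbutanamide | C[C@H](O[Si](C)(C)C(C)(C)C)CC(=O)N(C)OC | intermediate
24 | (7S)-7-(tert-butyldimethylsilyloxy)-1-(triethylsilyloxy)octane-3,5-dione | C[C@H](O[Si](C)(C)C(C)(C)C)CC(=O)CC(=O)CCO[Si](CC)(CC)CC | intermediate
25 | 6-[(2S)-2-(tert-butyldimethylsilyloxy)propyl]-2,3-dihydro-4H-pyran-4-one | C[C@H](O[Si](C)(C)C(C)(C)C)CC1=CC(=O)CCO1 | intermediate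
26 | methyl 2-{6-[(2S)-2-(tert-butyldimethylsilyloxy)propyl]-2,3-dihydro-4H-pyran-4-ylidene}acetate | COC(=O)C=C1CCOC(C[C@H](C)O[Si](C)(C)C(C)(C)C)=C1 | intermediate
27 | potassium 2-{6-[(2S)-2-(tert-butyldimethylsilyloxy)propyl]-2,3-dihydro-4H-pyran-4-ylidene}acetate | [K+].[O-]C(=O)C=C1CCOC(C[C@H](C)O[Si](C)(C)C(C)(C)C)=C1 | intermediate
28 | (2S,5S)-2-tert-butyl-5-methyl-1,3-dioxolan-4-one | C[C@@H]1O[C@H](C(C)(C)C)OC1=O | starting material
29 | 2-{6-[(2S)-2-(tert-butyldimethylsilyloxy)propyl]-2,3-dihydro-4H-pyran-4-ylidene}acetyl chloride | ClC(=O)C=C1CCOC(C[C@H](C)O[Si](C)(C)C(C)(C)C)=C1 | intermediate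
30 | (2S,5R)-2-tert-butyl-5-methyl-5-(2-{6-[(2S)-2-(tert-butyldimethylsilyloxy)propyl]-2,3-dihydro-4H-pyran-4-ylidene}acetyl)-1,3-dioxolan-4-one | C[C@]1(C(=O)C=C2CCOC(C[C@H](C)O[Si](C)(C)C(C)(C)C)=C2)O[C@H](C(C)(C)C)OC1=O | intermediate
31 | (7R)-3-[(2S)-2-(tert-butyldimethylsilyloxy)propyl]-7-hydroxy-7-methyl-1H-isochromene-6,8(5H,7H)-dione | C[C@H](O[Si](C)(C)C(C)(C)C)CC1=CC2=C(CO1)C(=O)[C@](C)(O)C(=O)C2 | intermediate
32 | (7R)-7-hydroxy-3-[(2S)-2-hydroxypropyl]-7-methyl-1H-isochromene-6,8(5H,7H)-dione | C[C@H](O)CC1=CC2=C(CO1)C(=O)[C@](C)(O)C(=O)C2 | intermediate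
33 | dienylidene-linked bis-azaphilone diol (free C7′–OH and side-chain OH; bis-TBS orsellinate) | O[C@@]1(C)C(=O)C2=C(C=C(C[C@H](C)O)OC2)/C(=C\C=C\C2=CC3=CC(=O)[C@](C)(OC(=O)c4c(C)cc(O[Si](C)(C)C(C)(C)C)cc4O[Si](C)(C)C(C)(C)C)C(=O)C3=CO2)C1=O | intermediate
34 | side-chain monoacetate of 33 (free C7′–OH) | O[C@@]1(C)C(=O)C2=C(C=C(C[C@H](C)OC(C)=O)OC2)/C(=C\C=C\C2=CC3=CC(=O)[C@](C)(OC(=O)c4c(C)cc(O[Si](C)(C)C(C)(C)C)cc4O[Si](C)(C)C(C)(C)C)C(=O)C3=CO2)C1=O | intermediate
35 | (R)-2-ethyloxirane ((R)-1,2-epoxybutane) | CC[C@@H]1CO1 | starting material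
36 | (R)-hept-6-en-3-ol | CC[C@@H](O)CCC=C | intermediate
37 | (R)-tert-butyl(hept-6-en-3-yloxy)dimethylsilane | CC[C@@H](O[Si](C)(C)C(C)(C)C)CCC=C | intermediate
38 | (R)-4-(tert-butyldimethylsilyloxy)hexanal | CC[C@@H](O[Si](C)(C)C(C)(C)C)CCC=O | intermediate
39 | (3,3-diisopropoxypropyl)triphenylphosphonium bromide | CC(C)OC(CC[P+](c1ccccc1)(c1ccccc1)c1ccccc1)OC(C)C.[Br-] | starting material
40 | tert-butyl{[(3R,6Z)-9,9-diisopropoxynon-6-en-3-yl]oxy}dimethylsilane | CC[C@@H](O[Si](C)(C)C(C)(C)C)CC/C=C\CC(OC(C)C)OC(C)C | intermediate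
41 | (3Z,7R)-7-(tert-butyldimethylsilyloxy)non-3-enal | CC[C@@H](O[Si](C)(C)C(C)(C)C)CC/C=C\CC=O | intermediate
42 | (8-carboxyoctyl)triphenylphosphonium bromide | OC(=O)CCCCCCCC[P+](c1ccccc1)(c1ccccc1)c1ccccc1.[Br-] | starting material
43 | (9Z,12Z,16R)-16-(tert-butyldimethylsilyloxy)octadeca-9,12-dienoic acid | CC[C@@H](O[Si](C)(C)C(C)(C)C)CC/C=C\C/C=C\CCCCCCCC(=O)O | intermediate
44 | (9Z,12Z,16R)-16-(tert-butyldimethylsilyloxy)octadeca-9,12-dienoic 2,4,6-trichlorobenzoic anhydride | CC[C@@H](O[Si](C)(C)C(C)(C)C)CC/C=C\C/C=C\CCCCCCCC(=O)OC(=O)c1c(Cl)cc(Cl)cc1Cl | intermediate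
45 | tris(tert-butyldimethylsilyl) ether of the target (16-O and both orsellinate phenols) | CC[C@@H](O[Si](C)(C)C(C)(C)C)CC/C=C\C/C=C\CCCCCCCC(=O)O[C@@]1(C)C(=O)C2=C(C=C(C[C@H](C)OC(C)=O)OC2)/C(=C\C=C\C2=CC3=CC(=O)[C@](C)(OC(=O)c4c(C)cc(O[Si](C)(C)C(C)(C)C)cc4O[Si](C)(C)C(C)(C)C)C(=O)C3=CO2)C1=O | intermediate
46 | target | CC[C@@H](O)CC/C=C\C/C=C\CCCCCCCC(=O)O[C@@]1(C)C(=O)C2=C(C=C(C[C@H](C)OC(C)=O)OC2)/C(=C\C=C\C2=CC3=CC(=O)[C@](C)(OC(=O)c4c(C)cc(O)cc4O)C(=O)C3=CO2)C1=O | target

## Step count and risks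

Total step count: 30. Longest linear sequence: 13 steps (1, 3, 4, 5, 6, 8, 9, 11, 12, 21, 22, 29, 30).

Three steps most likely to fail:

1. Step 8 (proposed new method). The hindered enolate may be acylated at oxygen instead of carbon. After γ-deprotonation, β-elimination of the ring oxygen from C1 (ring opening of the dienolate), or slow access to the dienolate rotamer that can close, may outrun the attack on C8. Fallback (known chemistry, sets out from 3 and returns at 15): the carbocycle is taken from an arene and the C7–O bond is made by oxidation. Weinreb amide 3 is reduced with DIBAL-H to (2E)-4,4-dimethoxybut-2-enal F1. Colvin homologation with lithiated trimethylsilyldiazomethane gives (3E)-5,5-dimethoxypent-3-en-1-yne F2. Sonogashira coupling with the known 6-bromo-2,4-dihydroxy-3-methylbenzaldehyde gives 2,4-dihydroxy-6-[(3E)-5,5-dimethoxypent-3-en-1-yn-1-yl]-3-methylbenzaldehyde F3. Copper(I)–sparteine–O2 hydroxylative dearomatisation, with the ligand enantiomer that leads to the 7S series, gives the dearomatised vinylogous acid F4. Copper- or gold-catalysed 6-endo-dig cycloisomerisation of the formyl oxygen onto the alkyne then closes the pyran to give 15.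

2. Step 19 (proposed new method). Besides the processes named for step 8, deprotonation at the side-chain CH2 on C3′ (ε-position) would give a trienolate that could close through C4′, a regiochemical leak. Fallback (known chemistry, sets out from 23 and returns at 31): Weinreb amide 23 is reduced with DIBAL-H to (S)-3-(tert-butyldimethylsilyloxy)butanal F5. Colvin homologation gives (S)-tert-butyldimethyl(pent-4-yn-2-yloxy)silane F6. Sonogashira coupling with 6-bromo-2,4-dihydroxy-3-methylbenzaldehyde gives the alkynylbenzaldehyde F7, and NaBH4 reduction gives the benzylic alcohol F8. Gold(I)-catalysed 6-endo-dig hydroalkoxylation gives (S)-3-[2-(tert-butyldimethylsilyloxy)propyl]-7-methyl-1H-isochromene-6,8-diol F9. Copper(I)–sparteine–O2 hydroxylative dearomatisation with the ligand enantiomer for the 7′R series then gives 31.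

3. Step 21. The condensation may lose chemoselectivity: Michael addition of a second vinylogous acid to the product, oxa-6π electrocyclisation of the Z-isomer to a 2H-pyran, or attack of the nucleophile on C1 of the azaphilone. Fallback (sets out from 32 and returns at 33): a stepwise Lewis-acid route replaces the amine-mediated condensation. Persilylation of 32 (TMSOTf, Et3N) gives the tris(trimethylsilyl) dienol ether F10. A BF3·OEt2-mediated Mukaiyama aldol addition of its C5′ to enal 20 at −78 °C, with mildly acidic work-up that removes the trimethylsilyl groups, gives the C9′ carbinol F11. Acid-mediated dehydration (CSA, CH2Cl2) of this doubly activated carbinol then gives 33.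

Further compounds
F1 | step 8 | (2E)-4,4-dimethoxybut-2-enal | COC(OC)/C=C/C=O
F2 | step 8 | (3E)-5,5-dimethoxypent-3-en-1-yne | COC(OC)/C=C/C#C
F3 | step 8 | 2,4-dihydroxy-6-[(3E)-5,5-dimethoxypent-3-en-1-yn-1-yl]-3-methylbenzaldehyde | COC(OC)/C=C/C#Cc1cc(O)c(C)c(O)c1C=O
F4 | step 8 | (5S)-4,5-dihydroxy-2-[(3E)-5,5-dimethoxypent-3-en-1-yn-1-yl]-5-methyl-6-oxocyclohexa-1,3-diene-1-carbaldehyde | COC(OC)/C=C/C#CC1=C(C=O)C(=O)[C@@](C)(O)C(O)=C1
F5 | step 19 | (S)-3-(tert-butyldimethylsilyloxy)butanal | C[C@H](O[Si](C)(C)C(C)(C)C)CC=O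
F6 | step 19 | (S)-tert-butyldimethyl(pent-4-yn-2-yloxy)silane | C[C@H](O[Si](C)(C)C(C)(C)C)CC#C
F7 | step 19 | 6-[(4S)-4-(tert-butyldimethylsilyloxy)pent-1-yn-1-yl]-2,4-dihydroxy-3-methylbenzaldehyde | C[C@H](O[Si](C)(C)C(C)(C)C)CC#Cc1cc(O)c(C)c(O)c1C=O
F8 | step 19 | 5-[(4S)-4-(tert-butyldimethylsilyloxy)pent-1-yn-1-yl]-4-(hydroxymethyl)-2-methylbenzene-1,3-diol | C[C@H](O[Si](C)(C)C(C)(C)C)CC#Cc1cc(O)c(C)c(O)c1CO
F9 | step 19 | (S)-3-[2-(tert-butyldimethylsilyloxy)propyl]-7-methyl-1H-isochromene-6,8-diol | C[C@H](O[Si](C)(C)C(C)(C)C)CC1=Cc2cc(O)c(C)c(O)c2CO1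
F10 | step 21 | (7R)-7-methyl-6,7-bis(trimethylsilyloxy)-3-[(2S)-2-(trimethylsilyloxy)propyl]-1H-isochromen-8(7H)-one | C[C@H](O[Si](C)(C)C)CC1=CC2=C(CO1)C(=O)[C@](C)(O[Si](C)(C)C)C(O[Si](C)(C)C)=C2
F11 | step 21 | aldol adduct of 32 (C5′) with enal 20 (C9′ carbinol; mixture of diastereomers at C5′ and C9′) | C[C@H](O)CC1=CC2=C(CO1)C(=O)[C@](C)(O)C(=O)C2C(O)/C=C/C1=CC2=CC(=O)[C@](C)(OC(=O)c3c(C)cc(O[Si](C)(C)C(C)(C)C)cc3O[Si](C)(C)C(C)(C)C)C(=O)C2=CO1
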